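**Strategy**

Everything rests on disconnecting the O1–C2 bond of the 2,3-dihydro-4H-pyran-4-one ring. C2, the stereocentre carrying the C19 chain, lies β to the C4 ketone, and O1 is the enol-ether oxygen of the O1–C6=C5–C4=O vinylogous ester, so a retro-oxa-Michael step opens the ring to a β-diketone enol and an enone in one chain. Forward, a single catalytic enantioselective 6-endo-trig cyclisation forms O1–C2, closes the only ring and sets the only stereocentre (2R). Its precursor is achiral (5E,16Z)-pentacosa-5,16-diene-2,4-dione, made by Horner–Wadsworth–Emmons olefination of (Z)-icos-11-enal with dimethyl (2,4-dioxopentyl)phosphonate.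

Key step: step 4

Remark on the chemistry: the sense of induction of the proposed cyclisation cannot be derived from a close precedent, so the quinine-derived catalyst is written and its quinidine-derived pseudoenantiomer would replace it should the quinine series favour 2S. The precursor 10 is used unprotected but is held as its sodium diketonate until a cold quench and taken into step 4 without storage. Ring numbering of 11 (O1, C2–C6) is used for the key step.

**Route**

Step 1
Reactants: 1 dimethyl (2-oxopropyl)phosphonate; 2 N-methoxy-N-methylacetamide
Product: 5 dimethyl (2,4-dioxopentyl)phosphonate, via ketophosphonate dianion 3 (not isolated), via amide tetrahedral adduct 4 (not isolated)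
Conditions: NaH (1.1 equiv), THF, 0 °C; n-BuLi (1.05 equiv), 0 °C; then 2, −78 → 0 °C; cold 1 M HCl
Reagents that add atoms: none
Why: Claisen-type C-acylation of the β-ketophosphonate 1,3-dianion 3 at its more nucleophilic terminal carbanion; the N-methoxy-N-methylamide gives the chelated tetrahedral adduct 4, which should survive until the acidic quench, so the acidic β-diketone 5 is released only on work-up and can neither quench a second equivalent of 3 nor be acylated twice; no stereocentre is formed.

Step 2
Reactants: 6 cis-11-eicosen-1-ol [(Z)-icos-11-en-1-ol]
Product: 7 (Z)-icos-11-enal
Conditions: TEMPO (10 mol%), PhI(OAc)2 (1.1 equiv), CH2Cl2, rt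
Reagents that add atoms: none
Why: oxoammonium-mediated (TEMPO/PhI(OAc)2) oxidation of a primary alcohol should stop at the aldehyde in anhydrous CH2Cl2 and leaves the isolated Z-alkene untouched and unisomerised; no stereocentre is involved.

Step 3
Reactants: 5 dimethyl (2,4-dioxopentyl)phosphonate; 7 (Z)-icos-11-enal
Product: 10 (5E,16Z)-pentacosa-5,16-diene-2,4-dione, via dioxophosphonate dianion 8 (not isolated), via sodium diketonate 9 (not isolated)
Conditions: NaH (2.2 equiv), THF, 0 °C; then 7, −20 °C → rt; cold 1 M HCl to pH 4–5; rapid chromatography, used at once
Reagents that add atoms: none
Why: Horner–Wadsworth–Emmons olefination through the 1,3-dianion 8, whose phosphorus-stabilised carbanion (not the diketonate carbon) adds to the aldehyde and eliminates dimethyl phosphate to give the E-enone expected of a stabilised phosphonate; the product rests as the chelated sodium diketonate 9, whose ring closure would have to generate a far more basic ketone enolate, so no uncatalysed cyclisation should occur before the cold quench, and the remote Z-alkene is not affected.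

Step 4
Reactants: 10 (5E,16Z)-pentacosa-5,16-diene-2,4-dione
Product: 11 (R)-6-methyl-2-[(Z)-nonadec-10-en-1-yl]-2,3-dihydro-4H-pyran-4-one
Conditions: quinine-derived squaramide 3-{[3,5-bis(trifluoromethyl)phenyl]amino}-4-{[(8α,9S)-6′-methoxycinchonan-9-yl]amino}cyclobut-3-ene-1,2-dione (10 mol%), toluene (0.05 M), −20 °C, Ar; then cold filtration through a silica plug to remove the catalyst
Reagents that add atoms: none
Why: Proposed new method: 10 reacts through its chelated enol, and the quinuclidine nitrogen of the catalyst is expected to take over the enol O–H as a general base while the two squaramide N–H bonds clamp the C4 carbonyl oxygen, which replaces the internal hydrogen bond, allows rotation about C4–C5 so that the enol oxygen faces the enone β-carbon, and lowers the enone LUMO, after which conjugate O-addition forms O1–C2 and the hydrogen-bonded enolate is protonated at C3 by the ammonium to release the vinylogous ester and free catalyst. The closest known reaction types are the amine–thiourea or amine–squaramide catalysed asymmetric intramolecular oxa-Michael cyclisations of ortho-hydroxyaryl enones to flavanones and chromanones, and the racemic acid- or base-mediated closure of 1-ene-3,5-diones to 2,3-dihydro-4H-pyran-4-ones, the new element being a diketone enol oxygen as nucleophile under enantiocontrol. The ring closes in the 6-endo-trig mode, both carbons of the attacked alkene ending up inside the six-membered ring O1–C2–C3–C4–C5–C6. C2 is set purely by catalyst control, the substrate being achiral: the catalyst-bound enol–enone array should expose one enantioface of the E-enone, and the catalyst pseudoenantiomer is chosen to give 2R. The step needs O- over C-alkylation and intra- over intermolecular addition, which the substrate secures because attack by the diketone carbon would require a four-membered ring, there is a single Michael acceptor, the isolated Z-alkene is inert, and dilution disfavours intermolecular C-Michael addition. Since the β-substituent is a plain alkyl chain the open form has no extended conjugation to lose, so the cyclic vinylogous ester is expected to be the thermodynamic product, while low temperature and prompt removal of the amine should keep retro-oxa-Michael re-opening (E1cB from C3) from eroding the enantiomeric purity.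

**Compound list**

1 | dimethyl (2-oxopropyl)phosphonate | CC(=O)CP(=O)(OC)OC | starting material
2 | N-methoxy-N-methylacetamide | CON(C)C(C)=O | starting material
3 | sodium lithium 1,3-dianion of dimethyl (2-oxopropyl)phosphonate (not isolated) | [Na+].[Li+].[CH2-]C(=O)[CH-]P(=O)(OC)OC | intermediate
4 | sodium lithium salt of the tetrahedral adduct of 3 with 2, dimethyl [4-(methoxy(methyl)amino)-4-oxido-2-oxopentyl]phosphonate carbanion (not isolated, racemic at the adduct carbon) | [Na+].[Li+].CON(C)C(C)([O-])CC(=O)[CH-]P(=O)(OC)OC | intermediate
5 | dimethyl (2,4-dioxopentyl)phosphonate | CC(=O)CC(=O)CP(=O)(OC)OC | intermediate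
6 | cis-11-eicosen-1-ol, (Z)-icos-11-en-1-ol | CCCCCCCC/C=C\CCCCCCCCCCO | starting material
7 | (Z)-icos-11-enal | CCCCCCCC/C=C\CCCCCCCCCC=O | intermediate
8 | disodium 1,3-dianion of dimethyl (2,4-dioxopentyl)phosphonate (not isolated) | [Na+].[Na+].CC(=O)[CH-]C(=O)[CH-]P(=O)(OC)OC | intermediate
9 | sodium diketonate of (5E,16Z)-pentacosa-5,16-diene-2,4-dione (not isolated) | [Na+].CCCCCCCC/C=C\CCCCCCCCC/C=C/C(=O)[CH-]C(C)=O | intermediate
10 | (5E,16Z)-pentacosa-5,16-diene-2,4-dione (drawn as the diketo form; mainly the chelated enol) | CCCCCCCC/C=C\CCCCCCCCC/C=C/C(=O)CC(C)=O | intermediate
11 | (R)-6-methyl-2-[(Z)-nonadec-10-en-1-yl]-2,3-dihydro-4H-pyran-4-one | CCCCCCCC/C=C\CCCCCCCCC[C@@H]1CC(=O)C=C(C)O1 | target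

**Step count**

Total steps: 4. Longest linear sequence: 3 steps (6 → 7 → 10 → 11, or equally 1 → 5 → 10 → 11).

**Steps most likely to fail**

1. Step 4 (the step carrying the label "Proposed new method:"). The closure may stall at an unfavourable or slowly reached equilibrium because the internal enol hydrogen bond resists reorganisation. Intermolecular C-Michael addition between two molecules may compete. Facial discrimination may be poor, or retro-oxa-Michael re-opening may erode the enantiomeric purity during reaction or work-up. The fallback uses known chemistry, sets out from aldehyde 7 and builds the ring by a [4+2] assembly instead. The electron-rich diene (3E)-4-methoxy-2-(trimethylsilyloxy)penta-1,3-diene F1 is prepared from commercial (E)-4-methoxypent-3-en-2-one (LDA, TMSCl, THF, −78 °C). It is combined with 7 under a chiral BINOL–titanium(IV) Lewis acid (BINOL/Ti(OiPr)4, 4 Å MS, toluene, 0 °C), a catalytic asymmetric hetero-Diels–Alder reaction established for aliphatic aldehydes with this diene type. The BINOL antipode is chosen to give the cycloadduct (2R)-6-methoxy-6-methyl-2-[(Z)-nonadec-10-en-1-yl]-4-(trimethylsilyloxy)-3,6-dihydro-2H-pyran F2 (epimers at C6). Brief treatment with TFA in CH2Cl2 at 0 °C removes methanol and the silyl group and rejoins the route at target 11. Compound 10 and the oxa-Michael step are bypassed. Material made this way would also serve to assign the configuration of the step 4 product.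

2. Step 3. The strongly basic dianion 8 may enolise the aldehyde and trigger self-condensation. Olefination may be sluggish because the carbanion sits in a chelated aggregate. Non-selective ring closure may set in during work-up. The fallback sets out from aldehyde 7. Olefination with the simple phosphonate 1 under mild LiCl/DBU conditions (MeCN, rt) should give (3E,14Z)-tricosa-3,14-dien-2-one F3. Its kinetic α′-lithium enolate (LiHMDS, 2.1 equiv, THF, −78 °C) is then C-acylated with 1-acetylbenzotriazole in a crossed Claisen condensation. A cold acidic quench returns to the route at ene-dione 10.

3. Step 1. O-acylation, or proton transfer from the acetyl group of 2 to the dianion, may return starting phosphonate. Premature collapse of adduct 4 may lead to over-acylation. The fallback sets out from phosphonate 1 through the same dianion 3 and replaces acylation by addition and oxidation. Aldol addition of 3 to acetaldehyde at −78 °C should give racemic dimethyl (4-hydroxy-2-oxopentyl)phosphonate F4. Oxidation of this β-hydroxy ketone with IBX (EtOAc, 75 °C) returns to the route at dioxophosphonate 5.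

Further compounds
F1 | step 4 | (3E)-4-methoxy-2-(trimethylsilyloxy)penta-1,3-diene | C=C(O[Si](C)(C)C)/C=C(\C)OC
F2 | step 4 | (2R)-6-methoxy-6-methyl-2-[(Z)-nonadec-10-en-1-yl]-4-(trimethylsilyloxy)-3,6-dihydro-2H-pyran (epimers at C6) | CCCCCCCC/C=C\CCCCCCCCC[C@@H]1CC(O[Si](C)(C)C)=CC(C)(OC)O1
F3 | step 3 | (3E,14Z)-tricosa-3,14-dien-2-one | CCCCCCCC/C=C\CCCCCCCCC/C=C/C(C)=O
F4 | step 1 | dimethyl (4-hydroxy-2-oxopentyl)phosphonate (racemic) | CC(O)CC(=O)CP(=O)(OC)OC
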